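**Retrosynthetic overview**

1. Feature (butenolide: O1, C2 lactone C=O, C3 enol, C4 phenyl, C5 quaternary; C6 = benzylic CH2; primed = chroman): the chroman oxygen O1' lies para to C6, so the arene comes from a 4-substituted phenol whose two ortho carbons are identical, and a 1,1-dimethylpropargyl ether on that oxygen can only annulate to one 2,2-dimethyl-2H-chromene (O1'–C2'–C3'=C4'–C4a').
2. Target 16 ⇐ chromene 15: one hydrogenation saturates C3'=C4' and removes the 3-O-benzyl group.
3. Pyran ring of 15 (bonds C4'–C4a' and O1'–C2') ⇐ aryl 1,1-dimethylpropargyl ether 11 by a thermal [3,3]-shift / 1,5-hydrogen shift / oxa-6π-electrocyclisation cascade.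
4. C5–C6 bond and the (R) centre ⇐ enantioselective phase-transfer benzylation of racemic 5-H butenolide 5 with bromide 10, which already carries the propargyl ether (from 4-hydroxybenzaldehyde and 3-chloro-3-methylbut-1-yne).
5. Butenolide ring ⇐ aldol/lactonisation of methyl phenylpyruvate with methyl glyoxylate. Ring order: butenolide first (step 1), pyran second (step 7).

Key step: step 7

The route is written for the pseudoenantiomer of the cinchona-derived ammonium salt that favours the (R)-configured quaternary centre.

**Route**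

Step 1
Reactants: 1 methyl phenylpyruvate; 2 methyl glyoxylate
Product: 4 racemic methyl 4-hydroxy-5-oxo-3-phenyl-2,5-dihydrofuran-2-carboxylate, via acyclic aldol adduct 3 (not isolated)
Conditions: Et3N (1.2 equiv), THF, 0 °C to rt, 1 added slowly to 2 (1.5 equiv, freshly distilled); then 1 M HCl
Reagents that add atoms: none
Why: Base-mediated cross-aldol addition of the enolate of 1 to the non-enolisable, highly electrophilic aldehyde 2 gives 3, whose hydroxyl lactonises onto the keto-ester carbonyl with loss of methanol and the α-keto lactone enolises to isotetronic acid 4 (aldol/lactonisation); C5 forms without control and is reset in step 6.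

Step 2
Reactants: 4 racemic methyl 4-hydroxy-5-oxo-3-phenyl-2,5-dihydrofuran-2-carboxylate
Product: 5 racemic methyl 4-(benzyloxy)-5-oxo-3-phenyl-2,5-dihydrofuran-2-carboxylate
Conditions: BnBr (1.0 equiv), K2CO3 (1.05 equiv), acetone, rt
Reagents that add atoms: benzyl bromide, BrCc1ccccc1
Why: Williamson O-alkylation of the acidic enol of the α-keto lactone, with only one equivalent of bromide so that the much less acidic C5–H is not benzylated.

Step 3
Reactants: 6 4-hydroxybenzaldehyde; 7 3-chloro-3-methylbut-1-yne
Product: 8 4-(2-methylbut-3-yn-2-yloxy)benzaldehyde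
Conditions: 7 (1.3 equiv), DBU (1.3 equiv), CuCl2·2H2O (0.5 mol%), MeCN, 0 °C
Reagents that add atoms: none
Why: Copper-catalysed propargylic substitution of the tertiary chloride by the phenoxide (through a copper acetylide/allenylidene-type intermediate) is the standard preparation of aryl 1,1-dimethylpropargyl ethers and suits acidic phenols such as 6.

Step 4
Reactants: 8 4-(2-methylbut-3-yn-2-yloxy)benzaldehyde
Product: 9 [4-(2-methylbut-3-yn-2-yloxy)phenyl]methanol
Conditions: NaBH4, MeOH, 0 °C
Reagents that add atoms: none
Why: Chemoselective borohydride reduction of the aryl aldehyde; the terminal alkyne and the tertiary ether are inert.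

Step 5
Reactants: 9 [4-(2-methylbut-3-yn-2-yloxy)phenyl]methanol
Product: 10 1-(bromomethyl)-4-(2-methylbut-3-yn-2-yloxy)benzene
Conditions: CBr4, PPh3, CH2Cl2, 0 °C; filtered through silica and used at once
Reagents that add atoms: tetrabromomethane, BrC(Br)(Br)Br
Why: Appel bromination converts the primary benzylic alcohol to the bromide under neutral conditions, so the acid-sensitive tertiary propargylic ether is not ionised.

Step 6
Reactants: 5 racemic methyl 4-(benzyloxy)-5-oxo-3-phenyl-2,5-dihydrofuran-2-carboxylate; 10 1-(bromomethyl)-4-(2-methylbut-3-yn-2-yloxy)benzene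
Product: 11 methyl (2R)-4-(benzyloxy)-2-{[4-(2-methylbut-3-yn-2-yloxy)phenyl]methyl}-5-oxo-3-phenyl-2,5-dihydrofuran-2-carboxylate
Conditions: 10 (1.2 equiv), O-allyl-N-(9-anthracenylmethyl)cinchoninium or -cinchonidinium bromide (10 mol%; the pseudoenantiomer that gives the (R) centre), powdered K2CO3, toluene, −20 °C
Reagents that add atoms: none
Why: Asymmetric phase-transfer-catalysed alkylation in which carbonate removes C5–H to give a planar 2-oxidofuran/ester enolate (erasing the racemic centre), whose tight ion pair with the chiral ammonium cation is benzylated by SN2 on its open face at C5, the ester-bearing terminus that restores the conjugated butenolide, so the (R) quaternary centre is set by the catalyst.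

Step 7
Reactants: 11 methyl (2R)-4-(benzyloxy)-2-{[4-(2-methylbut-3-yn-2-yloxy)phenyl]methyl}-5-oxo-3-phenyl-2,5-dihydrofuran-2-carboxylate
Product: 15 methyl (2R)-4-(benzyloxy)-2-[(2,2-dimethyl-2H-chromen-6-yl)methyl]-5-oxo-3-phenyl-2,5-dihydrofuran-2-carboxylate, via allenyl cyclohexadienone 12 (not isolated), via ortho-allenylphenol 13 (not isolated), via ortho-quinone methide 14 (not isolated)
Conditions: PhNEt2, 150 °C, argon; cold 1 M HCl wash
Reagents that add atoms: none
Why: Heating starts an aromatic propargyl Claisen ([3,3]-sigmatropic) shift that breaks the ether O–C bond and joins the alkyne terminus to an ortho carbon (the C4'–C4a' bond), giving dienone 12, which enolises to allenylphenol 13. A 1,5-hydrogen shift from the phenolic O–H to the central allene carbon then gives the (Z)-ortho-quinone methide 14, whose oxatriene closes the pyran ring by a thermally allowed disrotatory oxa-6π-electrocyclisation, forming the new O1'–C2' bond and restoring aromaticity. The closest known reaction type is the thermal rearrangement of aryl 1,1-dimethylpropargyl ethers to 2,2-dimethyl-2H-chromenes. No stereocentre is created, and the quaternary C5 has no α-hydrogen, so it cannot epimerise at this temperature. Regioselectivity is degenerate because the para-substituted ring offers two identical ortho carbons; six-membered closure is secured by the absence of strong base or fluoride (which would divert 13 to a benzofuran by 5-exo attack of the phenoxide) and by the gem-dimethyl group, which accelerates the [3,3] step. The benzyl enol ether, methyl ester and lactone are expected to survive heating in the weakly basic solvent, which also buffers adventitious acid.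

Step 8
Reactants: 15 methyl (2R)-4-(benzyloxy)-2-[(2,2-dimethyl-2H-chromen-6-yl)methyl]-5-oxo-3-phenyl-2,5-dihydrofuran-2-carboxylate
Product: 16 4'-dehydroxy aspernolide A, methyl (2R)-2-[(2,2-dimethyl-3,4-dihydro-2H-chromen-6-yl)methyl]-4-hydroxy-5-oxo-3-phenyl-2,5-dihydrofuran-2-carboxylate
Conditions: H2 (1 atm), 10% Pd/C, EtOAc, rt
Reagents that add atoms: none
Why: Heterogeneous catalytic hydrogenation saturates the cis-disubstituted chromene C3'=C4' bond and hydrogenolyses the benzylic C–O bond of the enol ether in one operation, while the tetrasubstituted enolic C3=C4 bond, the ester, the lactone and the quaternary C5 should be untouched.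

**Compound list**

1 | methyl phenylpyruvate (methyl 2-oxo-3-phenylpropanoate) | COC(=O)C(=O)Cc1ccccc1 | starting material
2 | methyl glyoxylate (methyl 2-oxoacetate) | COC(=O)C=O | starting material
3 | dimethyl 2-hydroxy-4-oxo-3-phenylpentanedioate (acyclic aldol adduct, racemic diastereomer mixture) | COC(=O)C(O)C(c1ccccc1)C(=O)C(=O)OC | intermediate (not isolated)
4 | racemic methyl 4-hydroxy-5-oxo-3-phenyl-2,5-dihydrofuran-2-carboxylate | COC(=O)C1OC(=O)C(O)=C1c1ccccc1 | intermediate
5 | racemic methyl 4-(benzyloxy)-5-oxo-3-phenyl-2,5-dihydrofuran-2-carboxylate | COC(=O)C1OC(=O)C(OCc2ccccc2)=C1c1ccccc1 | intermediate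
6 | 4-hydroxybenzaldehyde | O=Cc1ccc(O)cc1 | starting material
7 | 3-chloro-3-methylbut-1-yne | CC(C)(Cl)C#C | starting material
8 | 4-(2-methylbut-3-yn-2-yloxy)benzaldehyde | O=Cc1ccc(OC(C)(C)C#C)cc1 | intermediate
9 | [4-(2-methylbut-3-yn-2-yloxy)phenyl]methanol | OCc1ccc(OC(C)(C)C#C)cc1 | intermediate
10 | 1-(bromomethyl)-4-(2-methylbut-3-yn-2-yloxy)benzene | BrCc1ccc(OC(C)(C)C#C)cc1 | intermediate
11 | methyl (2R)-4-(benzyloxy)-2-{[4-(2-methylbut-3-yn-2-yloxy)phenyl]methyl}-5-oxo-3-phenyl-2,5-dihydrofuran-2-carboxylate | COC(=O)[C@]1(Cc2ccc(OC(C)(C)C#C)cc2)OC(=O)C(OCc2ccccc2)=C1c1ccccc1 | intermediate (key-step precursor)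
12 | methyl (2R)-4-(benzyloxy)-2-{[3-(3-methylbuta-1,2-dien-1-yl)-4-oxocyclohexa-1,5-dien-1-yl]methyl}-5-oxo-3-phenyl-2,5-dihydrofuran-2-carboxylate (epimer mixture at the ring sp3 carbon) | COC(=O)[C@]1(CC2=CC(C=C=C(C)C)C(=O)C=C2)OC(=O)C(OCc2ccccc2)=C1c1ccccc1 | intermediate (not isolated)
13 | methyl (2R)-4-(benzyloxy)-2-{[4-hydroxy-3-(3-methylbuta-1,2-dien-1-yl)phenyl]methyl}-5-oxo-3-phenyl-2,5-dihydrofuran-2-carboxylate | COC(=O)[C@]1(Cc2ccc(O)c(C=C=C(C)C)c2)OC(=O)C(OCc2ccccc2)=C1c1ccccc1 | intermediate (not isolated)
14 | methyl (2R)-4-(benzyloxy)-2-{[(3Z)-3-(3-methylbut-2-en-1-ylidene)-4-oxocyclohexa-1,5-dien-1-yl]methyl}-5-oxo-3-phenyl-2,5-dihydrofuran-2-carboxylate | COC(=O)[C@]1(CC2=C/C(=C/C=C(C)C)C(=O)C=C2)OC(=O)C(OCc2ccccc2)=C1c1ccccc1 | intermediate (not isolated)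
15 | methyl (2R)-4-(benzyloxy)-2-[(2,2-dimethyl-2H-chromen-6-yl)methyl]-5-oxo-3-phenyl-2,5-dihydrofuran-2-carboxylate | COC(=O)[C@]1(Cc2ccc3c(c2)C=CC(C)(C)O3)OC(=O)C(OCc2ccccc2)=C1c1ccccc1 | intermediate (key-step product)
16 | 4'-dehydroxy aspernolide A, methyl (2R)-2-[(2,2-dimethyl-3,4-dihydro-2H-chromen-6-yl)methyl]-4-hydroxy-5-oxo-3-phenyl-2,5-dihydrofuran-2-carboxylate | COC(=O)[C@]1(Cc2ccc3c(c2)CCC(C)(C)O3)OC(=O)C(O)=C1c1ccccc1 | target

**Step count and risks**

Total step count: 8. Longest linear sequence: 6 (steps 3, 4, 5, 6, 7, 8, from 4-hydroxybenzaldehyde).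

Steps most likely to fail:

Step 6. The chiral ion pair may discriminate poorly between the two faces of the planar enolate. The ambident furanolate may also react partly at C3 or at oxygen, and the electron-rich benzylic bromide may decompose under base before it is consumed. Fallback, setting out from 5 (with 10) and returning at 11: the benzylation is run without a chiral catalyst (Bu4NBr, K2CO3, DMF, 0 °C) to give racemic methyl 4-(benzyloxy)-2-{[4-(2-methylbut-3-yn-2-yloxy)phenyl]methyl}-5-oxo-3-phenyl-2,5-dihydrofuran-2-carboxylate F1. The enantiomers are then separated by preparative chromatography on a polysaccharide chiral stationary phase, which is feasible because the quaternary centre cannot racemise. The (R)-enantiomer is 11, and methyl (2S)-4-(benzyloxy)-2-{[4-(2-methylbut-3-yn-2-yloxy)phenyl]methyl}-5-oxo-3-phenyl-2,5-dihydrofuran-2-carboxylate F2 is set aside. The configuration would be assigned by chiroptical correlation of the final product with the natural series.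

Step 7. On the fully assembled substrate, prolonged heating may cause thermal elimination of the tertiary propargyl group to the free phenol, migration or loss of the benzyl enol ether, or stalling at the allenylphenol with diversion to a benzofuran. Fallback, setting out from 8 and returning at 15: the same pericyclic cascade is run earlier on the small, robust aldehyde 8 (PhNEt2, 150 °C) to give 2,2-dimethyl-2H-chromene-6-carbaldehyde F3. Reduction (NaBH4, MeOH, 0 °C) gives (2,2-dimethyl-2H-chromen-6-yl)methanol F4, and Appel bromination (CBr4, PPh3, CH2Cl2, 0 °C) gives 6-(bromomethyl)-2,2-dimethyl-2H-chromene F5. F5 is used at once in the phase-transfer benzylation of 5 under the conditions of step 6, which gives 15 directly, so no late-stage heating is needed.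

Step 1. Self-aldol of methyl phenylpyruvate, which leads to its own lactone dimer, may compete with the cross-aldol. Oligomerised or hydrated glyoxylate would react sluggishly and make this worse. Fallback, setting out from 1 and returning at 4: the enol of 1 is silylated (TMSCl, Et3N, CH2Cl2, 0 °C) to methyl (Z)-3-phenyl-2-(trimethylsilyloxy)prop-2-enoate F6. A directed Mukaiyama aldol addition of F6 to 2 (Sc(OTf)3, 10 mol%, CH2Cl2, −78 to 0 °C) followed by acidic desilylation (1 M HCl, THF) gives aldol adduct 3, which lactonises to 4. The pyruvate can then act only as the nucleophile.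

**Further compounds**

F1 | step 6 | racemic methyl 4-(benzyloxy)-2-{[4-(2-methylbut-3-yn-2-yloxy)phenyl]methyl}-5-oxo-3-phenyl-2,5-dihydrofuran-2-carboxylate | COC(=O)C1(Cc2ccc(OC(C)(C)C#C)cc2)OC(=O)C(OCc2ccccc2)=C1c1ccccc1
F2 | step 6 | methyl (2S)-4-(benzyloxy)-2-{[4-(2-methylbut-3-yn-2-yloxy)phenyl]methyl}-5-oxo-3-phenyl-2,5-dihydrofuran-2-carboxylate | COC(=O)[C@@]1(Cc2ccc(OC(C)(C)C#C)cc2)OC(=O)C(OCc2ccccc2)=C1c1ccccc1
F3 | step 7 | 2,2-dimethyl-2H-chromene-6-carbaldehyde | CC1(C)C=Cc2cc(C=O)ccc2O1
F4 | step 7 | (2,2-dimethyl-2H-chromen-6-yl)methanol | CC1(C)C=Cc2cc(CO)ccc2O1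
F5 | step 7 | 6-(bromomethyl)-2,2-dimethyl-2H-chromene | CC1(C)C=Cc2cc(CBr)ccc2O1
F6 | step 1 | methyl (Z)-3-phenyl-2-(trimethylsilyloxy)prop-2-enoate | COC(=O)/C(O[Si](C)(C)C)=C/c1ccccc1
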